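**Plan**

1. Retrosynthetic cuts: the C2′–O7 ketal bond and the C3′–O bond go back to a 2′,3′-epoxide of a 2,3-diarylchromone. The C3′–C8 bond is cut to tri-O-benzylapigenin (metalated at C3′) and an 8-bromoflavan. The flavan C3–C4 bond is cut by placing an NH between C3 and C4, giving a 2-aryl-tetrahydro-1,4-benzoxazepine, which comes from a salicylaldehyde and an azido alcohol.
2. Forward order: azido alcohol → aryl ether (Mitsunobu) → seven-membered oxazepine (aza-Wittig, reduction) → contraction to the six-membered pyran by loss of N2 → C8 bromination → Negishi union with the chromone → epoxidation of C2′=C3′ → acid (MOM loss, closure of the dihydrofuran ring on C2′) → hydrogenolysis.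
3. Enabling feature: C4 of the flavan is a CH2 benzylic to the phloroglucinol ring A and C3 is a plain CH2. A C3–NH–C4 bridge is therefore a benzylic secondary amine that can be built from an aldehyde and an azide and then excised, while the only stereocentre of that ring (C2) lies outside the reacting atoms.
4. Stereochemistry: C2 (S) from CBS reduction of an α-azido ketone followed by Mitsunobu inversion. C3′ (R) from catalyst-controlled Jacobsen–Katsuki epoxidation. C2′ (R) follows because only the cis-fused bicyclic ketal can form.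

Key step: step 6

Locants: lower flavan O1, C2–C4, ring A (C4a–C8a), ring B; upper unit primed (O1′, ketal carbon C2′, carbinol carbon C3′, carbonyl C4′, rings A′ and B′).
Assumption: the (R,R) antipode of the (salen)MnCl catalyst in step 10 is taken to deliver oxygen to the face of C2′=C3′ that gives the (2′R,3′R) epoxide; if the sense were opposite, the (S,S) antipode would be used with nothing else changed.

**Route**

Step 1
Reactants: 1 2,4,6-trihydroxybenzaldehyde
Product: 2 2-hydroxy-4,6-bis(methoxymethoxy)benzaldehyde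
Conditions: MOMCl (2.1 equiv), iPr2NEt, CH2Cl2, 0 °C
Reagents that add atoms: chloromethyl methyl ether, COCCl
Why: Williamson-type O-alkylation; the para OH and one ortho OH react, while the second ortho OH is held by the hydrogen bond to the aldehyde and stays free for step 4.

Step 2
Reactants: 3 2-bromo-1-[4-(benzyloxy)phenyl]ethan-1-one
Product: 4 2-azido-1-[4-(benzyloxy)phenyl]ethan-1-one
Conditions: NaN3, acetone/H2O, 0 °C to rt
Reagents that add atoms: sodium azide, [Na+].[N-]=[N+]=[N-]
Why: SN2 displacement of an α-bromo ketone by azide.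

Step 3
Reactants: 4 2-azido-1-[4-(benzyloxy)phenyl]ethan-1-one
Product: 5 (S)-2-azido-1-[4-(benzyloxy)phenyl]ethan-1-ol
Conditions: (S)-2-methyl-CBS-oxazaborolidine (10 mol %), BH3·SMe2, THF, 0 °C; aqueous work-up
Reagents that add atoms: none
Why: Corey–Bakshi–Shibata reduction with aryl as the large and CH2N3 as the small group should deliver hydride in the same spatial sense as for acetophenone, which here is named (S) because CH2N3 outranks aryl.

Step 4
Reactants: 2 2-hydroxy-4,6-bis(methoxymethoxy)benzaldehyde; 5 (S)-2-azido-1-[4-(benzyloxy)phenyl]ethan-1-ol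
Product: 6 2-{(1R)-2-azido-1-[4-(benzyloxy)phenyl]ethoxy}-4,6-bis(methoxymethoxy)benzaldehyde
Conditions: PPh3, DIAD (betaine pre-formed), THF, 0 °C to rt
Reagents that add atoms: none
Why: Mitsunobu etherification of a secondary benzylic alcohol by a phenol goes with inversion and should give the (R) ether, the spatial arrangement of flavan C2 (S); the β-azido group disfavours an SN1 leak and the pre-formed betaine keeps free PPh3 away from the azide.

Step 5
Reactants: 6 2-{(1R)-2-azido-1-[4-(benzyloxy)phenyl]ethoxy}-4,6-bis(methoxymethoxy)benzaldehyde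
Product: 9 (2R)-2-[4-(benzyloxy)phenyl]-6,8-bis(methoxymethoxy)-2,3,4,5-tetrahydro-1,4-benzoxazepine, via iminophosphorane 7 (not isolated), via cyclic imine 8 (not isolated)
Conditions: PPh3, THF, rt to 50 °C; then NaBH4, MeOH, 0 °C
Reagents that add atoms: none
Why: Staudinger reaction followed by intramolecular aza-Wittig condensation on the ortho aldehyde should close the seven-membered ring, and hydride reduces the C=N bond; the stereocentre is not touched.

Step 6
Reactants: 9 (2R)-2-[4-(benzyloxy)phenyl]-6,8-bis(methoxymethoxy)-2,3,4,5-tetrahydro-1,4-benzoxazepine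
Product: 12 (2S)-2-[4-(benzyloxy)phenyl]-5,7-bis(methoxymethoxy)-3,4-dihydro-2H-chromene, via N-aminated hydrazide 10 (not isolated), via isodiazene 11 (not isolated)
Conditions: N-(benzyloxy)-N-(pivaloyloxy)-4-(trifluoromethyl)benzamide (1.5 equiv), THF, 45 °C
Reagents that add atoms: none
Why: The secondary amine attacks the electrophilic nitrogen of the anomeric amide (SN2 at N, pivalate leaves) to give hydrazide 10, which expels benzyl 4-(trifluoromethyl)benzoate to form isodiazene 11; loss of N2 leaves a short-lived singlet radical pair (ring-A benzylic radical at C4, primary radical at C3) still tied together through C2–O1–C8a–C4a, and its collapse forms the C3–C4 bond. The closest known reaction type is the nitrogen deletion of secondary benzylic amines with anomeric amides, which contracts cyclic amines by one atom. The only ring closed is the dihydropyran, by radical–radical recombination of the 1,6-diradical (seven-membered oxazepine to six-membered pyran), not by an ionic closure. No stereocentre is created: C2 keeps the configuration set in steps 3 and 4 and is not a radical site, so (R)-9 becomes (S)-12 only through the change in substituent priorities. The step needs recombination to outrun β-scission of the C2–O1 bond from the C3 radical (which would give an ortho-quinone methide and 4-(benzyloxy)styrene) and tautomerisation of 11 to a hydrazone; the benzylic stabilisation at C4, the short tether and the mild temperature should secure this.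

Step 7
Reactants: 12 (2S)-2-[4-(benzyloxy)phenyl]-5,7-bis(methoxymethoxy)-3,4-dihydro-2H-chromene
Product: 13 (2S)-2-[4-(benzyloxy)phenyl]-8-bromo-5,7-bis(methoxymethoxy)-3,4-dihydro-2H-chromene
Conditions: NBS (1.0 equiv), CH2Cl2, −78 to 0 °C, dark
Reagents that add atoms: N-bromosuccinimide, O=C1CCC(=O)N1Br
Why: Electrophilic aromatic bromination; of the two free ring-A positions C8 (flanked by the ring oxygen O1) is the less hindered and is the usual site in 5,7-di-O-protected flavans, whereas C6 sits between two MOM ethers.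

Step 8
Reactants: 14 apigenin
Product: 15 5,7-bis(benzyloxy)-2-[4-(benzyloxy)phenyl]-4H-chromen-4-one
Conditions: BnBr (4 equiv), K2CO3, DMF, 80 °C
Reagents that add atoms: benzyl bromide, BrCc1ccccc1
Why: Williamson etherification; heating and excess reagent are used because the chelated 5-OH reacts last.

Step 9
Reactants: 15 5,7-bis(benzyloxy)-2-[4-(benzyloxy)phenyl]-4H-chromen-4-one; 13 (2S)-2-[4-(benzyloxy)phenyl]-8-bromo-5,7-bis(methoxymethoxy)-3,4-dihydro-2H-chromene
Product: 18 5,7-bis(benzyloxy)-2-[4-(benzyloxy)phenyl]-3-{(2S)-2-[4-(benzyloxy)phenyl]-5,7-bis(methoxymethoxy)-3,4-dihydro-2H-chromen-8-yl}-4H-chromen-4-one, via 3-lithioflavone 16 (not isolated), via 3-(chlorozincio)flavone 17 (not isolated)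
Conditions: LiN(iPr)2, THF, −78 °C; ZnCl2, −78 to 0 °C; then 13, Pd2(dba)3 (2.5 mol %), RuPhos (10 mol %), THF, 65 °C
Reagents that add atoms: none
Why: Carbonyl-directed C3 lithiation of the flavone, transmetalation to zinc and Negishi coupling with the hindered, electron-rich aryl bromide under a dialkylbiarylphosphine–palladium catalyst suited to four ortho substituents; no stereocentre is formed, and any slow rotation about C3′–C8 is of no consequence because that axis disappears in step 11.

Step 10
Reactants: 18 5,7-bis(benzyloxy)-2-[4-(benzyloxy)phenyl]-3-{(2S)-2-[4-(benzyloxy)phenyl]-5,7-bis(methoxymethoxy)-3,4-dihydro-2H-chromen-8-yl}-4H-chromen-4-one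
Product: 19 (2R,3R)-5,7-bis(benzyloxy)-2-[4-(benzyloxy)phenyl]-3-{(2S)-2-[4-(benzyloxy)phenyl]-5,7-bis(methoxymethoxy)-3,4-dihydro-2H-chromen-8-yl}-2,3-epoxy-2,3-dihydro-4H-chromen-4-one
Conditions: (R,R)-(salen)MnCl [salen = N,N′-bis(3,5-di-tert-butylsalicylidene)cyclohexane-1,2-diamine dianion] (10 mol %), dimethyldioxirane (acetone solution), CH2Cl2, −20 to 0 °C
Reagents that add atoms: dimethyldioxirane, CC1(C)OO1
Why: Jacobsen–Katsuki epoxidation, precedented for the C2=C3 bond of 3-arylchromones: the chiral (salen)Mn-oxo species should deliver oxygen to one face of C2′=C3′ and so fix C3′ as (R) with C2′ necessarily syn, and since flavan C2 is already fixed the wrong-face product is a diastereomer that chromatography can remove.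

Step 11
Reactants: 19 (2R,3R)-2′,3′-epoxide
Product: 22 tetra-O-benzyl ether of the target (benzyl on O5′, O7′, O4 of ring B′ and O4 of ring B; 5-OH and 3′-OH free; 2S,2′R,3′R), via methanol adduct 20 (not isolated), via deprotected methanol adduct 21 (not isolated)
Conditions: conc. HCl (5 equiv), MeOH/THF 1:1, 40 °C
Reagents that add atoms: none
Why: Acid-catalysed epoxide opening at the ketal-type carbon C2′ (oxocarbenium ion stabilised by O1′ and ring B′, held reversibly as the methanol adduct), acetal exchange of both MOM ethers with methanol, and capture of C2′ by the freed 7-OH in a five-membered ring closure; C3′ keeps its C–O bond, and C2′ becomes (R) because the furan ring can only be cis-fused, which places ring B′ syn to the 3′-OH.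

Step 12
Reactants: 22 tetra-O-benzyl ether of the target
Product: 23 CNP0208300.2 (target)
Conditions: H2 (1 atm), Pd(OH)2/C, THF/MeOH 1:1, rt
Reagents that add atoms: none
Why: Hydrogenolysis of four aryl benzyl ethers; the cyclic benzylic C–O bonds at C2 and C2′ and the tertiary 3′-OH should be much slower to cleave under neutral conditions at 1 atm, and no stereocentre is touched.

**Compound list**

1 | 2,4,6-trihydroxybenzaldehyde | O=Cc1c(O)cc(O)cc1O | starting material
2 | 2-hydroxy-4,6-bis(methoxymethoxy)benzaldehyde | O=Cc1c(O)cc(OCOC)cc1OCOC | intermediate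
3 | 2-bromo-1-[4-(benzyloxy)phenyl]ethan-1-one | O=C(CBr)c1ccc(OCc2ccccc2)cc1 | starting material
4 | 2-azido-1-[4-(benzyloxy)phenyl]ethan-1-one | O=C(CN=[N+]=[N-])c1ccc(OCc2ccccc2)cc1 | intermediate
5 | (S)-2-azido-1-[4-(benzyloxy)phenyl]ethan-1-ol | O[C@H](CN=[N+]=[N-])c1ccc(OCc2ccccc2)cc1 | intermediate
6 | 2-{(1R)-2-azido-1-[4-(benzyloxy)phenyl]ethoxy}-4,6-bis(methoxymethoxy)benzaldehyde | O=Cc1c(O[C@@H](CN=[N+]=[N-])c2ccc(OCc3ccccc3)cc2)cc(OCOC)cc1OCOC | intermediate
7 | iminophosphorane of 6 (N=PPh3 in place of N3) | O=Cc1c(O[C@@H](CN=P(c2ccccc2)(c2ccccc2)c2ccccc2)c2ccc(OCc3ccccc3)cc2)cc(OCOC)cc1OCOC | intermediate (not isolated)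
8 | (2R)-2-[4-(benzyloxy)phenyl]-6,8-bis(methoxymethoxy)-2,3-dihydro-1,4-benzoxazepine (cyclic imine) | COCOc1cc(OCOC)c2c(c1)O[C@@H](CN=C2)c1ccc(OCc2ccccc2)cc1 | intermediate (not isolated)
9 | (2R)-2-[4-(benzyloxy)phenyl]-6,8-bis(methoxymethoxy)-2,3,4,5-tetrahydro-1,4-benzoxazepine | COCOc1cc(OCOC)c2c(c1)O[C@@H](CNC2)c1ccc(OCc2ccccc2)cc1 | intermediate
10 | N4-[N-(benzyloxy)-4-(trifluoromethyl)benzamido] derivative of 9 (hydrazide) | COCOc1cc(OCOC)c2c(c1)O[C@@H](CN(C2)N(OCc1ccccc1)C(=O)c1ccc(C(F)(F)F)cc1)c1ccc(OCc2ccccc2)cc1 | intermediate (not isolated)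
11 | isodiazene (1,1-diazene) of 9 | COCOc1cc(OCOC)c2c(c1)O[C@@H](C[N+](=[N-])C2)c1ccc(OCc2ccccc2)cc1 | intermediate (not isolated)
12 | (2S)-2-[4-(benzyloxy)phenyl]-5,7-bis(methoxymethoxy)-3,4-dihydro-2H-chromene | COCOc1cc(OCOC)c2c(c1)O[C@H](c1ccc(OCc3ccccc3)cc1)CC2 | intermediate
13 | (2S)-2-[4-(benzyloxy)phenyl]-8-bromo-5,7-bis(methoxymethoxy)-3,4-dihydro-2H-chromene | COCOc1cc(OCOC)c2c(c1Br)O[C@H](c1ccc(OCc3ccccc3)cc1)CC2 | intermediate
14 | apigenin (5,7-dihydroxy-2-(4-hydroxyphenyl)-4H-chromen-4-one) | O=c1cc(-c2ccc(O)cc2)oc2cc(O)cc(O)c12 | starting material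
15 | 5,7-bis(benzyloxy)-2-[4-(benzyloxy)phenyl]-4H-chromen-4-one | O=c1cc(-c2ccc(OCc3ccccc3)cc2)oc2cc(OCc3ccccc3)cc(OCc3ccccc3)c12 | intermediate
16 | 3-lithio derivative of 15 | [Li]c1c(-c2ccc(OCc3ccccc3)cc2)oc2cc(OCc3ccccc3)cc(OCc3ccccc3)c2c1=O | intermediate (not isolated)
17 | 3-(chlorozincio) derivative of 15 | Cl[Zn]c1c(-c2ccc(OCc3ccccc3)cc2)oc2cc(OCc3ccccc3)cc(OCc3ccccc3)c2c1=O | intermediate (not isolated)
18 | 5,7-bis(benzyloxy)-2-[4-(benzyloxy)phenyl]-3-{(2S)-2-[4-(benzyloxy)phenyl]-5,7-bis(methoxymethoxy)-3,4-dihydro-2H-chromen-8-yl}-4H-chromen-4-one | O=c1c(-c2c(OCOC)cc(OCOC)c3c2O[C@H](c2ccc(OCc4ccccc4)cc2)CC3)c(-c2ccc(OCc3ccccc3)cc2)oc2cc(OCc3ccccc3)cc(OCc3ccccc3)c12 | intermediate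
19 | (2R,3R)-2,3-epoxide of 18 (2,3-epoxy-2,3-dihydro-4H-chromen-4-one; flavan part 2S) | O=C1c2c(OCc3ccccc3)cc(OCc3ccccc3)cc2O[C@]2(c3ccc(OCc4ccccc4)cc3)O[C@]12c1c(OCOC)cc(OCOC)c2c1O[C@H](c1ccc(OCc3ccccc3)cc1)CC2 | intermediate
20 | 2′-methoxy-3′-hydroxy chromanone from methanolysis of 19 (C3′ as in 19, C2′ epimer mixture, MOM groups intact) | O=C1c2c(OCc3ccccc3)cc(OCc3ccccc3)cc2OC(OC)(c2ccc(OCc3ccccc3)cc2)[C@@]1(O)c1c(OCOC)cc(OCOC)c2c1O[C@H](c1ccc(OCc3ccccc3)cc1)CC2 | intermediate (not isolated)
21 | 20 without the two MOM groups (5,7-dihydroxyflavan part) | O=C1c2c(OCc3ccccc3)cc(OCc3ccccc3)cc2OC(OC)(c2ccc(OCc3ccccc3)cc2)[C@@]1(O)c1c(O)cc(O)c2c1O[C@H](c1ccc(OCc3ccccc3)cc1)CC2 | intermediate (not isolated)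
22 | tetra-O-benzyl ether of the target (2S,2′R,3′R; benzyl on O5′, O7′, ring B′ and ring B oxygens) | O=C1c2c(OCc3ccccc3)cc(OCc3ccccc3)cc2O[C@@]2(c3ccc(OCc4ccccc4)cc3)Oc3cc(O)c4c(c3[C@@]12O)O[C@H](c1ccc(OCc3ccccc3)cc1)CC4 | intermediate
23 | CNP0208300.2: (2S)-4′,5-dihydroxyflavan joined through O7–C2′ and C8–C3′ to (2′R,3′R)-3′,5′,7′-trihydroxy-2′-(4-hydroxyphenyl)chroman-4′-one (cis-fused benzofuro[3,2-b]chromenone) | O=C1c2c(O)cc(O)cc2O[C@@]2(c3ccc(O)cc3)Oc3cc(O)c4c(c3[C@@]12O)O[C@H](c1ccc(O)cc1)CC4 | target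

**Count and risks**

Total steps: 12. Longest linear sequence: 10 (steps 2, 3, 4, 5, 6, 7, 9, 10, 11, 12).

Steps most likely to fail:

1. Step 6. After loss of N2 the radical pair may fragment by β-scission of the C2–O1 bond (an ortho-quinone methide and a styrene, whose recombination would be stereorandom), or the isodiazene may tautomerise to a hydrazone. The result would be erosion of the ee or poor conversion to the contracted ring. Fallback: setting out from 2, Claisen–Schmidt condensation with purchased 1-[4-(benzyloxy)phenyl]ethan-1-one (CC(=O)c1ccc(OCc2ccccc2)cc1; KOH, EtOH) should give (E)-1-[4-(benzyloxy)phenyl]-3-[2-hydroxy-4,6-bis(methoxymethoxy)phenyl]prop-2-en-1-one F1. Conjugate hydrogenation with H2 and RhCl(PPh3)3 (benzyl ethers are spared) should give 1-[4-(benzyloxy)phenyl]-3-[2-hydroxy-4,6-bis(methoxymethoxy)phenyl]propan-1-one F2. CBS reduction with the (S) catalyst and BH3·SMe2 should give (R)-1-[4-(benzyloxy)phenyl]-3-[2-hydroxy-4,6-bis(methoxymethoxy)phenyl]propan-1-ol F3. Intramolecular Mitsunobu etherification (PPh3, DIAD) then closes the pyran directly with inversion and comes back to the route at 12.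

2. Step 10. Oxygen transfer to the crowded tetrasubstituted C2′=C3′ bond (flanked by ring B′ and the di-ortho-substituted ring A) may be slow, facial discrimination may be poor, and the electron-rich ring A may be oxidised instead. Fallback: setting out from 18, HCl in MeOH/THF should remove the MOM groups to give the 5,7-dihydroxyflavan-8-yl chromone F7. With KOt-Bu in THF at −40 °C the 7-phenoxide should add to C2′ (oxa-Michael, reversible) to give the potassium enolate of the cis-fused benzofurochromanone F8. This enolate is hydroxylated at C3′ in the same flask by an enantiopure (camphorsulfonyl)oxaziridine, the antipode being chosen to favour the required diastereomer (Algar–Flynn–Oyamada-type logic with a chiral oxidant). The sequence comes back to the route at 22, and the diastereomers are separated there if needed.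

3. Step 9. Transmetalation and reductive elimination may be slow in forming a bond with four ortho substituents, so protonation of the arylzinc and reduction of the aryl bromide may compete. Fallback: setting out from 15, lithiation with LiN(iPr)2 (via 16) and quenching with I2 should give 5,7-bis(benzyloxy)-2-[4-(benzyloxy)phenyl]-3-iodo-4H-chromen-4-one F4. Setting out from 13, bromine–lithium exchange with n-BuLi at −78 °C gives the 8-lithioflavan F5, which is trapped with 2-isopropoxy-4,4,5,5-tetramethyl-1,3,2-dioxaborolane to give the flavan-8-yl pinacol boronate F6. Suzuki–Miyaura coupling of F4 and F6 (Pd(OAc)2, SPhos, K3PO4, toluene/H2O, 90 °C) comes back to the route at 18.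

**Further compounds**

F1 | step 6 | (E)-1-[4-(benzyloxy)phenyl]-3-[2-hydroxy-4,6-bis(methoxymethoxy)phenyl]prop-2-en-1-one | O=C(/C=C/c1c(O)cc(OCOC)cc1OCOC)c1ccc(OCc2ccccc2)cc1
F2 | step 6 | 1-[4-(benzyloxy)phenyl]-3-[2-hydroxy-4,6-bis(methoxymethoxy)phenyl]propan-1-one | O=C(CCc1c(O)cc(OCOC)cc1OCOC)c1ccc(OCc2ccccc2)cc1
F3 | step 6 | (R)-1-[4-(benzyloxy)phenyl]-3-[2-hydroxy-4,6-bis(methoxymethoxy)phenyl]propan-1-ol | O[C@H](CCc1c(O)cc(OCOC)cc1OCOC)c1ccc(OCc2ccccc2)cc1
F4 | step 9 | 5,7-bis(benzyloxy)-2-[4-(benzyloxy)phenyl]-3-iodo-4H-chromen-4-one | O=c1c(I)c(-c2ccc(OCc3ccccc3)cc2)oc2cc(OCc3ccccc3)cc(OCc3ccccc3)c12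
F5 | step 9 | (2S)-2-[4-(benzyloxy)phenyl]-8-lithio-5,7-bis(methoxymethoxy)-3,4-dihydro-2H-chromene | COCOc1cc(OCOC)c2c(c1[Li])O[C@H](c1ccc(OCc3ccccc3)cc1)CC2
F6 | step 9 | (2S)-2-[4-(benzyloxy)phenyl]-5,7-bis(methoxymethoxy)-8-(4,4,5,5-tetramethyl-1,3,2-dioxaborolan-2-yl)-3,4-dihydro-2H-chromene | COCOc1cc(OCOC)c2c(c1B1OC(C)(C)C(C)(C)O1)O[C@H](c1ccc(OCc3ccccc3)cc1)CC2
F7 | step 10 | 5,7-bis(benzyloxy)-2-[4-(benzyloxy)phenyl]-3-{(2S)-2-[4-(benzyloxy)phenyl]-5,7-dihydroxy-3,4-dihydro-2H-chromen-8-yl}-4H-chromen-4-one | O=c1c(-c2c(O)cc(O)c3c2O[C@H](c2ccc(OCc4ccccc4)cc2)CC3)c(-c2ccc(OCc3ccccc3)cc2)oc2cc(OCc3ccccc3)cc(OCc3ccccc3)c12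
F8 | step 10 | potassium enolate of the oxa-Michael adduct of F7 (O7 bonded to C2′, C3′=C4′–O− K+, C2′ epimers in equilibrium, drawn with 5-OH protonated) | [K+].[O-]C1=C2c3c(cc(O)c4c3O[C@H](c3ccc(OCc5ccccc5)cc3)CC4)OC2(c2ccc(OCc3ccccc3)cc2)Oc2cc(OCc3ccccc3)cc(OCc3ccccc3)c12
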